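**Plan**

1. Clerodane numbering is used (ring A = C1–C5 and C10, ring B = C5–C10, side chain C11–C16). The retrosynthesis removes the C15 icosanoate and a C16 silyl ether, then cuts C12–C13 (sp3–sp2 Suzuki–Miyaura coupling of a C9-vinyl decalin with a (Z)-vinyl iodide made from but-2-yne-1,4-diol).
2. Enabling feature: ring A is a cyclohexene whose only double bond, C3=C4, lies opposite the C1–C10 bond, and C5 and C10 are also bridged by C6–C9 of ring B. Cutting C1–C2 and C5–C10 together therefore opens both rings to an acyclic 1,3,9-decatriene (diene C2=C3–C4=C5, dienophile C10=C1).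
3. Helpers: a phenylsulfonyl group on C1 activates the dienophile and is removed with Na(Hg). The second alkenyl group on C9, a plain vinyl group, is not activated and later becomes C11–C12.
4. Forward order: Ireland–Claisen rearrangement (C8–C9), acetoacetate dianion alkylation (C6–C7), enol triflate and Negishi methylation (C5–C19), Wittig (C2=C3), Horner–Wadsworth–Emmons (C1=C10), Diels–Alder (rings A and B together), desulfonylation, Suzuki–Miyaura (C12–C13), acylation, desilylation.
5. Stereochemistry: C8 and C9 come from the enantioselective Ireland–Claisen rearrangement. C5 and C10 come from the Diels–Alder step. The C4=C5 geometry comes from a chelated (Z)-enol triflate, and the C13=C14 geometry from trans-hydroalumination/iodination followed by stereoretentive coupling.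

Key step: step 16

Assumption: the (4R,5R) antipode of the bromoborane controller is written in step 4; both antipodes are available, and the one that delivers the (2S,3S) acid 7 is the one to be used.

**Step 1**
Reactants: 1 3-methylbut-2-en-1-ol; 2 propanoyl chloride
Product: 3 3-methylbut-2-en-1-yl propanoate
Conditions: pyridine, DMAP (cat.), CH2Cl2, 0 °C → rt
Reagents that add atoms: none
Why: Esterification of a primary allylic alcohol with an acid chloride under nucleophilic catalysis should be clean and forms no stereocentre.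

**Step 2**
Reactants: 3 3-methylbut-2-en-1-yl propanoate
Product: 4 (2E)-4-hydroxy-3-methylbut-2-en-1-yl propanoate
Conditions: SeO2 (cat.), t-BuOOH, CH2Cl2, rt
Reagents that add atoms: tert-butyl hydroperoxide, CC(C)(C)OO
Why: The Riley allylic oxidation (ene reaction then [2,3]-shift) hydroxylates the (E)-methyl group of a trisubstituted alkene selectively, so the (E)-allylic alcohol should result with the ester untouched.

**Step 3**
Reactants: 4 (2E)-4-hydroxy-3-methylbut-2-en-1-yl propanoate
Product: 5 (2E)-4-[(tert-butyldimethylsilyl)oxy]-3-methylbut-2-en-1-yl propanoate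
Conditions: TBSCl, imidazole, DMF, rt
Reagents that add atoms: tert-butyldimethylsilyl chloride, CC(C)(C)[Si](C)(C)Cl
Why: Silylation of the primary alcohol protects the future C10 oxygen through the enolate, hydride and organometallic steps that follow.

**Step 4**
Reactants: 5 (2E)-4-[(tert-butyldimethylsilyl)oxy]-3-methylbut-2-en-1-yl propanoate
Product: 7 (2S,3S)-3-{[(tert-butyldimethylsilyl)oxy]methyl}-2,3-dimethylpent-4-enoic acid, via boron enolate 6 (not isolated)
Conditions: (4R,5R)-2-bromo-1,3-bis{[3,5-bis(trifluoromethyl)phenyl]sulfonyl}-4,5-diphenyl-1,3,2-diazaborolidine, Et3N, toluene–hexane, −78 °C → 4 °C; aqueous acidic work-up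
Reagents that add atoms: none
Why: In this enantioselective Ireland–Claisen ([3,3]-sigmatropic) rearrangement the E(O)-boron enolate (methyl axial) and the (E)-alkene (C9 methyl axial, silyloxymethyl equatorial) should pass through a chair transition state that gives the syn relationship of C8 and the quaternary C9, while the C2-symmetric sulfonamide ligand on boron selects the enolate face and so the absolute configuration.

**Step 5**
Reactants: 7 (2S,3S)-3-{[(tert-butyldimethylsilyl)oxy]methyl}-2,3-dimethylpent-4-enoic acid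
Product: 8 (2S,3S)-3-{[(tert-butyldimethylsilyl)oxy]methyl}-2,3-dimethylpent-4-en-1-ol
Conditions: LiAlH4, THF, 0 °C → rt
Reagents that add atoms: none
Why: Hydride reduction of the carboxylic acid to the primary alcohol proceeds through the carboxylate, so the α-stereocentre should not epimerise and the silyl ether and vinyl group are inert.

**Step 6**
Reactants: 8 (2S,3S)-3-{[(tert-butyldimethylsilyl)oxy]methyl}-2,3-dimethylpent-4-en-1-ol
Product: 9 tert-butyl{[(2S,3S)-2-ethenyl-4-iodo-2,3-dimethylbutyl]oxy}dimethylsilane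
Conditions: I2, PPh3, imidazole, CH2Cl2, 0 °C → rt
Reagents that add atoms: iodine, II
Why: Appel-type iodination converts the primary alcohol into the iodide under neutral conditions without touching the stereocentres.

**Step 7**
Reactants: 9 tert-butyl{[(2S,3S)-2-ethenyl-4-iodo-2,3-dimethylbutyl]oxy}dimethylsilane; 10 methyl 2-methyl-3-oxobutanoate
Product: 12 methyl (6R,7S)-7-{[(tert-butyldimethylsilyl)oxy]methyl}-2,6,7-trimethyl-3-oxonon-8-enoate (mixture at C2), via acetoacetate dianion 11 (not isolated)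
Conditions: 10, NaH, THF, 0 °C; n-BuLi, 0 °C; then 9, DMPU, 0 °C → rt
Reagents that add atoms: none
Why: In this dianion alkylation (SN2) the terminal carbanion of the β-keto ester dianion is the more nucleophilic site, so it should join C6 to C7 and leave the β-keto ester ready for the next step; the C2 epimers converge later.

**Step 8**
Reactants: 12 methyl (6R,7S)-7-{[(tert-butyldimethylsilyl)oxy]methyl}-2,6,7-trimethyl-3-oxonon-8-enoate
Product: 13 methyl (2Z,6R,7S)-7-{[(tert-butyldimethylsilyl)oxy]methyl}-2,6,7-trimethyl-3-{[(trifluoromethyl)sulfonyl]oxy}nona-2,8-dienoate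
Conditions: NaH, THF, 0 °C; PhNTf2, 0 °C → rt
Reagents that add atoms: N-phenylbis(trifluoromethanesulfonimide), O=S(=O)(N(c1ccccc1)S(=O)(=O)C(F)(F)F)C(F)(F)F
Why: O-Sulfonylation of the sodium-chelated β-keto ester enolate should give the (Z)-enol triflate (triflate cis to the ester), which fixes the geometry of the future tetrasubstituted C4=C5 alkene.

**Step 9**
Reactants: 13 methyl (2Z,6R,7S)-7-{[(tert-butyldimethylsilyl)oxy]methyl}-2,6,7-trimethyl-3-{[(trifluoromethyl)sulfonyl]oxy}nona-2,8-dienoate
Product: 14 methyl (2E,6R,7S)-7-{[(tert-butyldimethylsilyl)oxy]methyl}-2,3,6,7-tetramethylnona-2,8-dienoate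
Conditions: MeZnCl, Pd(PPh3)4 (cat.), THF, rt → 50 °C
Reagents that add atoms: methylzinc chloride, C[Zn]Cl
Why: Negishi coupling of the activated β-triflyloxy enoate at zerovalent palladium proceeds with retention of alkene geometry, so the new methyl group (C19) should end cis to the ester and the chain trans to it.

**Step 10**
Reactants: 14 methyl (2E,6R,7S)-7-{[(tert-butyldimethylsilyl)oxy]methyl}-2,3,6,7-tetramethylnona-2,8-dienoate
Product: 15 (2E,6R,7S)-7-{[(tert-butyldimethylsilyl)oxy]methyl}-2,3,6,7-tetramethylnona-2,8-dien-1-ol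
Conditions: i-Bu2AlH, CH2Cl2, −78 °C
Reagents that add atoms: none
Why: 1,2-Reduction of the enoate with an aluminium hydride should give the allylic alcohol without touching the alkene geometry.

**Step 11**
Reactants: 15 (2E,6R,7S)-7-{[(tert-butyldimethylsilyl)oxy]methyl}-2,3,6,7-tetramethylnona-2,8-dien-1-ol
Product: 16 (2E,6R,7S)-7-{[(tert-butyldimethylsilyl)oxy]methyl}-2,3,6,7-tetramethylnona-2,8-dienal
Conditions: MnO2, CH2Cl2, rt
Reagents that add atoms: none
Why: Heterogeneous allylic oxidation with MnO2 is neutral and should give the enal without E/Z isomerisation.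

**Step 12**
Reactants: 16 (2E,6R,7S)-7-{[(tert-butyldimethylsilyl)oxy]methyl}-2,3,6,7-tetramethylnona-2,8-dienal
Product: 17 tert-butyl{[(2S,3R,6E)-2-ethenyl-2,3,6,7-tetramethylnona-6,8-dien-1-yl]oxy}dimethylsilane
Conditions: Ph3PCH3Br, KN(SiMe3)2, THF, 0 °C; then 16, −78 → 0 °C
Reagents that add atoms: methyltriphenylphosphonium bromide, C[P+](c1ccccc1)(c1ccccc1)c1ccccc1.[Br-]
Why: Wittig methylenation of the enal at low temperature should complete the diene (C2=C3) and keep the tetrasubstituted alkene geometry.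

**Step 13**
Reactants: 17 tert-butyl{[(2S,3R,6E)-2-ethenyl-2,3,6,7-tetramethylnona-6,8-dien-1-yl]oxy}dimethylsilane
Product: 18 (2S,3R,6E)-2-ethenyl-2,3,6,7-tetramethylnona-6,8-dien-1-ol
Conditions: Bu4NF, THF, rt
Reagents that add atoms: none
Why: Fluoride-induced desilylation frees the neopentyl alcohol under conditions to which the diene and vinyl group are inert.

**Step 14**
Reactants: 18 (2S,3R,6E)-2-ethenyl-2,3,6,7-tetramethylnona-6,8-dien-1-ol
Product: 19 (2S,3R,6E)-2-ethenyl-2,3,6,7-tetramethylnona-6,8-dienal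
Conditions: Dess–Martin periodinane, CH2Cl2, rt
Reagents that add atoms: none
Why: Dess–Martin oxidation should give the aldehyde, which has a quaternary α-carbon and therefore can neither epimerise nor move its vinyl group into conjugation.

**Step 15**
Reactants: 19 (2S,3R,6E)-2-ethenyl-2,3,6,7-tetramethylnona-6,8-dienal
Product: 20 {[(1E,3S,4R,7E)-3-ethenyl-3,4,7,8-tetramethyldeca-1,7,9-trien-1-yl]sulfonyl}benzene
Conditions: (EtO)2P(O)CH2SO2Ph, NaH, THF, 0 °C → rt
Reagents that add atoms: diethyl [(phenylsulfonyl)methyl]phosphonate, CCOP(=O)(CS(=O)(=O)c1ccccc1)OCC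
Why: Horner–Wadsworth–Emmons olefination with the sulfonyl-stabilised phosphonate should give the (E)-vinyl sulfone, which installs C1 together with the removable activating group.

**Step 16**
Reactants: 20 {[(1E,3S,4R,7E)-3-ethenyl-3,4,7,8-tetramethyldeca-1,7,9-trien-1-yl]sulfonyl}benzene
Product: 21 (1S,2R,4aR,8R,8aR)-1-ethenyl-1,2,4a,5-tetramethyl-8-(phenylsulfonyl)-1,2,3,4,4a,7,8,8a-octahydronaphthalene
Conditions: toluene (high dilution), BHT (cat.), 150 °C, sealed tube
Reagents that add atoms: none
Why: This is a thermal intramolecular Diels–Alder reaction, a concerted suprafacial [4+2] cycloaddition of the C2=C3–C4=C5 diene to the sulfonyl-activated C10=C1 alkene; the closest known reaction type is the intramolecular Diels–Alder reaction of 1,3,9-decatrienes with a terminal (E)-sulfonylvinyl or nitrovinyl dienophile used as an ethylene equivalent. Ring A closes as the cyclohexene of the [4+2] event (bonds C1–C2 and C5–C10), and ring B closes in the same event because the four-carbon tether C6–C9 spans the diene terminus C5 and the dienophile carbon C10, so that C5–C10 becomes the fusion bond of a bicyclo[4.4.0] system. C5 and C10 are set together: the (E) geometry of the C4=C5 alkene puts the tether outside and the C19 methyl inside the diene, and the anti (tether-exo, sulfone-endo) transition state with a chair-like tether should then give the trans ring fusion, the quaternary C9 with its two extra substituents disfavouring the tether-endo (cis) alternative. The diene face is chosen by C8 and C9: the chair that keeps the C8 methyl equatorial places the C9 methyl axial and the C9 vinyl equatorial, which is the 5R,10R arrangement, and since this preference is modest in energy the minor trans-fused isomer is to be removed at the sulfone stage. C1 follows from the (E) geometry of the vinyl sulfone and is of no consequence because the sulfone leaves in step 17. The step needs chemoselection between the two alkenyl groups on C9, which is secured because only the sulfonyl-bearing one is activated, and a temperature that stays below the onset of 1,5-hydrogen shift in the (Z)-methyl-substituted diene.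

**Step 17**
Reactants: 21 (1S,2R,4aR,8R,8aR)-1-ethenyl-1,2,4a,5-tetramethyl-8-(phenylsulfonyl)-1,2,3,4,4a,7,8,8a-octahydronaphthalene
Product: 22 (1S,2R,4aR,8aR)-1-ethenyl-1,2,4a,5-tetramethyl-1,2,3,4,4a,7,8,8a-octahydronaphthalene
Conditions: Na(Hg) (6%), Na2HPO4, MeOH–THF, −20 → 0 °C
Reagents that add atoms: none
Why: Reductive desulfonylation (electron transfer, C–S cleavage, protonation) removes the activating group from a secondary carbon that has no β-leaving group, so the isolated alkenes and all stereocentres should be retained.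

**Step 18**
Reactants: 23 but-2-yne-1,4-diol
Product: 24 4-[(tert-butyldimethylsilyl)oxy]but-2-yn-1-ol
Conditions: NaH (1 equiv), THF, 0 °C; TBSCl, rt
Reagents that add atoms: tert-butyldimethylsilyl chloride, CC(C)(C)[Si](C)(C)Cl
Why: Monosilylation of a symmetrical diol through its sparingly soluble monoalkoxide should differentiate the two hydroxyl groups that become O15 and O16.

**Step 19**
Reactants: 24 4-[(tert-butyldimethylsilyl)oxy]but-2-yn-1-ol
Product: 26 (2Z)-4-[(tert-butyldimethylsilyl)oxy]-3-iodobut-2-en-1-ol, via cyclic vinylaluminate 25 (not isolated)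
Conditions: NaAlH2(OCH2CH2OMe)2, THF, 0 °C; EtOAc; then I2, −78 → 0 °C
Reagents that add atoms: iodine, II
Why: Hydroxyl-directed trans-hydroalumination of the propargylic alcohol delivers hydride to the proximal carbon and aluminium to the distal one inside a five-membered chelate, so iodinolysis with retention should give the vinyl iodide with iodine cis to the hydroxymethyl group.

**Step 20**
Reactants: 22 (1S,2R,4aR,8aR)-1-ethenyl-1,2,4a,5-tetramethyl-1,2,3,4,4a,7,8,8a-octahydronaphthalene; 26 (2Z)-4-[(tert-butyldimethylsilyl)oxy]-3-iodobut-2-en-1-ol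
Product: 28 (2E)-3-{[(tert-butyldimethylsilyl)oxy]methyl}-5-[(1S,2R,4aR,8aR)-1,2,4a,5-tetramethyl-1,2,3,4,4a,7,8,8a-octahydronaphthalen-1-yl]pent-2-en-1-ol, via B-alkyl-9-BBN adduct 27 (not isolated)
Conditions: 9-BBN dimer, THF, rt → 60 °C; then 26, Pd(dppf)Cl2 (cat.), AsPh3, Cs2CO3, DMF–H2O, rt
Reagents that add atoms: none
Why: 9-BBN hydroborates the monosubstituted vinyl group in preference to the trisubstituted ring alkene, and the B-alkyl Suzuki–Miyaura coupling with the vinyl iodide retains the alkene geometry, so C12 should end cis to C15 as the target requires.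

**Step 21**
Reactants: 28 (2E)-3-{[(tert-butyldimethylsilyl)oxy]methyl}-5-[(1S,2R,4aR,8aR)-1,2,4a,5-tetramethyl-1,2,3,4,4a,7,8,8a-octahydronaphthalen-1-yl]pent-2-en-1-ol; 29 icosanoyl chloride
Product: 30 (2E)-3-{[(tert-butyldimethylsilyl)oxy]methyl}-5-[(1S,2R,4aR,8aR)-1,2,4a,5-tetramethyl-1,2,3,4,4a,7,8,8a-octahydronaphthalen-1-yl]pent-2-en-1-yl icosanoate
Conditions: pyridine, DMAP (cat.), CH2Cl2, 0 °C → rt
Reagents that add atoms: none
Why: Acylation of the only free hydroxyl group (O15) with the fatty acid chloride places the ester unambiguously, because O16 is still silylated.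

**Step 22**
Reactants: 30 (2E)-3-{[(tert-butyldimethylsilyl)oxy]methyl}-5-[(1S,2R,4aR,8aR)-1,2,4a,5-tetramethyl-1,2,3,4,4a,7,8,8a-octahydronaphthalen-1-yl]pent-2-en-1-yl icosanoate
Product: 31 (2E)-3-(hydroxymethyl)-5-[(1S,2R,4aR,8aR)-1,2,4a,5-tetramethyl-1,2,3,4,4a,7,8,8a-octahydronaphthalen-1-yl]pent-2-en-1-yl icosanoate (CNP0168335.1)
Conditions: HF·pyridine, pyridine, THF, 0 °C → rt
Reagents that add atoms: none
Why: Buffered fluoride desilylation frees O16 without cleaving the allylic ester, and acyl migration is excluded because the two oxygenated carbons are trans across the C13=C14 alkene.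

**Compound list**

1 | 3-methylbut-2-en-1-ol | CC(C)=CCO | starting material
2 | propanoyl chloride | CCC(=O)Cl | starting material
3 | 3-methylbut-2-en-1-yl propanoate | CCC(=O)OCC=C(C)C | intermediate
4 | (2E)-4-hydroxy-3-methylbut-2-en-1-yl propanoate | CCC(=O)OC/C=C(\C)CO | intermediate
5 | (2E)-4-[(tert-butyldimethylsilyl)oxy]-3-methylbut-2-en-1-yl propanoate | CCC(=O)OC/C=C(\C)CO[Si](C)(C)C(C)(C)C | intermediate
6 | E(O)-boron enolate of 5 carrying the (4R,5R)-1,3-bis{[3,5-bis(trifluoromethyl)phenyl]sulfonyl}-4,5-diphenyl-1,3,2-diazaborolidin-2-yl group on oxygen | C/C=C(/OB1N(S(=O)(=O)c2cc(C(F)(F)F)cc(C(F)(F)F)c2)[C@H](c2ccccc2)[C@@H](c2ccccc2)N1S(=O)(=O)c1cc(C(F)(F)F)cc(C(F)(F)F)c1)OC/C=C(\C)CO[Si](C)(C)C(C)(C)C | intermediate (not isolated)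
7 | (2S,3S)-3-{[(tert-butyldimethylsilyl)oxy]methyl}-2,3-dimethylpent-4-enoic acid | C=C[C@@](CO[Si](C)(C)C(C)(C)C)(C)[C@H](C)C(=O)O | intermediate
8 | (2S,3S)-3-{[(tert-butyldimethylsilyl)oxy]methyl}-2,3-dimethylpent-4-en-1-ol | C=C[C@@](CO[Si](C)(C)C(C)(C)C)(C)[C@H](C)CO | intermediate
9 | tert-butyl{[(2S,3S)-2-ethenyl-4-iodo-2,3-dimethylbutyl]oxy}dimethylsilane | C=C[C@@](CO[Si](C)(C)C(C)(C)C)(C)[C@H](C)CI | intermediate
10 | methyl 2-methyl-3-oxobutanoate | CC(=O)C(C)C(=O)OC | starting material
11 | sodium lithium dianion of methyl 2-methyl-3-oxobutanoate | [Na+].[Li+].C=C([O-])C(C)=C([O-])OC | intermediate (not isolated)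
12 | methyl (6R,7S)-7-{[(tert-butyldimethylsilyl)oxy]methyl}-2,6,7-trimethyl-3-oxonon-8-enoate (mixture at C2) | C=C[C@@](CO[Si](C)(C)C(C)(C)C)(C)[C@H](C)CCC(=O)C(C)C(=O)OC | intermediate
13 | methyl (2Z,6R,7S)-7-{[(tert-butyldimethylsilyl)oxy]methyl}-2,6,7-trimethyl-3-{[(trifluoromethyl)sulfonyl]oxy}nona-2,8-dienoate | C=C[C@@](CO[Si](C)(C)C(C)(C)C)(C)[C@H](C)CC/C(OS(=O)(=O)C(F)(F)F)=C(\C)C(=O)OC | intermediate
14 | methyl (2E,6R,7S)-7-{[(tert-butyldimethylsilyl)oxy]methyl}-2,3,6,7-tetramethylnona-2,8-dienoate | C=C[C@@](CO[Si](C)(C)C(C)(C)C)(C)[C@H](C)CC/C(C)=C(\C)C(=O)OC | intermediate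
15 | (2E,6R,7S)-7-{[(tert-butyldimethylsilyl)oxy]methyl}-2,3,6,7-tetramethylnona-2,8-dien-1-ol | C=C[C@@](CO[Si](C)(C)C(C)(C)C)(C)[C@H](C)CC/C(C)=C(\C)CO | intermediate
16 | (2E,6R,7S)-7-{[(tert-butyldimethylsilyl)oxy]methyl}-2,3,6,7-tetramethylnona-2,8-dienal | C=C[C@@](CO[Si](C)(C)C(C)(C)C)(C)[C@H](C)CC/C(C)=C(\C)C=O | intermediate
17 | tert-butyl{[(2S,3R,6E)-2-ethenyl-2,3,6,7-tetramethylnona-6,8-dien-1-yl]oxy}dimethylsilane | C=C[C@@](CO[Si](C)(C)C(C)(C)C)(C)[C@H](C)CC/C(C)=C(\C)C=C | intermediate
18 | (2S,3R,6E)-2-ethenyl-2,3,6,7-tetramethylnona-6,8-dien-1-ol | C=C[C@@](CO)(C)[C@H](C)CC/C(C)=C(\C)C=C | intermediate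
19 | (2S,3R,6E)-2-ethenyl-2,3,6,7-tetramethylnona-6,8-dienal | C=C[C@@](C=O)(C)[C@H](C)CC/C(C)=C(\C)C=C | intermediate
20 | {[(1E,3S,4R,7E)-3-ethenyl-3,4,7,8-tetramethyldeca-1,7,9-trien-1-yl]sulfonyl}benzene | C=C[C@@](/C=C/S(=O)(=O)c1ccccc1)(C)[C@H](C)CC/C(C)=C(\C)C=C | intermediate
21 | (1S,2R,4aR,8R,8aR)-1-ethenyl-1,2,4a,5-tetramethyl-8-(phenylsulfonyl)-1,2,3,4,4a,7,8,8a-octahydronaphthalene | C=C[C@@]1(C)[C@H](C)CC[C@@]2(C)C(C)=CC[C@@H](S(=O)(=O)c3ccccc3)[C@H]12 | intermediate
22 | (1S,2R,4aR,8aR)-1-ethenyl-1,2,4a,5-tetramethyl-1,2,3,4,4a,7,8,8a-octahydronaphthalene | C=C[C@@]1(C)[C@H](C)CC[C@@]2(C)C(C)=CCC[C@H]12 | intermediate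
23 | but-2-yne-1,4-diol | OCC#CCO | starting material
24 | 4-[(tert-butyldimethylsilyl)oxy]but-2-yn-1-ol | OCC#CCO[Si](C)(C)C(C)(C)C | intermediate
25 | sodium cyclic vinylaluminate (five-membered O–Al–C chelate with two 2-methoxyethoxy ligands) | [Na+].COCCO[Al-]1(OCCOC)OCC=C1CO[Si](C)(C)C(C)(C)C | intermediate (not isolated)
26 | (2Z)-4-[(tert-butyldimethylsilyl)oxy]-3-iodobut-2-en-1-ol | OC/C=C(/CO[Si](C)(C)C(C)(C)C)I | intermediate
27 | 9-{2-[(1S,2R,4aR,8aR)-1,2,4a,5-tetramethyl-1,2,3,4,4a,7,8,8a-octahydronaphthalen-1-yl]ethyl}-9-borabicyclo[3.3.1]nonane | C1CCC2CCCC1B2CC[C@@]1(C)[C@H](C)CC[C@@]2(C)C(C)=CCC[C@H]12 | intermediate (not isolated)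
28 | (2E)-3-{[(tert-butyldimethylsilyl)oxy]methyl}-5-[(1S,2R,4aR,8aR)-1,2,4a,5-tetramethyl-1,2,3,4,4a,7,8,8a-octahydronaphthalen-1-yl]pent-2-en-1-ol | OC/C=C(/CO[Si](C)(C)C(C)(C)C)CC[C@@]1(C)[C@H](C)CC[C@@]2(C)C(C)=CCC[C@H]12 | intermediate
29 | icosanoyl chloride | CCCCCCCCCCCCCCCCCCCC(=O)Cl | starting material
30 | (2E)-3-{[(tert-butyldimethylsilyl)oxy]methyl}-5-[(1S,2R,4aR,8aR)-1,2,4a,5-tetramethyl-1,2,3,4,4a,7,8,8a-octahydronaphthalen-1-yl]pent-2-en-1-yl icosanoate | CCCCCCCCCCCCCCCCCCCC(=O)OC/C=C(/CO[Si](C)(C)C(C)(C)C)CC[C@@]1(C)[C@H](C)CC[C@@]2(C)C(C)=CCC[C@H]12 | intermediate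
31 | (2E)-3-(hydroxymethyl)-5-[(1S,2R,4aR,8aR)-1,2,4a,5-tetramethyl-1,2,3,4,4a,7,8,8a-octahydronaphthalen-1-yl]pent-2-en-1-yl icosanoate | CCCCCCCCCCCCCCCCCCCC(=O)OC/C=C(/CO)CC[C@@]1(C)[C@H](C)CC[C@@]2(C)C(C)=CCC[C@H]12 | target

**Step count**

Total step count: 22. Longest linear sequence: 20 steps (steps 1–17 and 20–22).

**Steps most likely to fail**

Step 16. The diene carries an inside methyl group on C5, so the cycloaddition may be too slow below the temperature at which 1,5-hydrogen shift and polymerisation begin. Endo/exo and facial selection may also erode at 150 °C. The fallback replaces the sulfone by a nitro group as activating group, which reacts at much lower temperature and prefers the endo mode more strongly. It sets out from aldehyde 19. A Henry reaction with nitromethane (KOt-Bu cat., THF–t-BuOH) should give the nitro alcohol (3S,4R,7E)-3-ethenyl-3,4,7,8-tetramethyl-1-nitrodeca-7,9-dien-2-ol F1. Dehydration (MsCl, Et3N, 0 °C) should give the nitrotriene (1E,3S,4R,7E)-3-ethenyl-3,4,7,8-tetramethyl-1-nitrodeca-1,7,9-triene F2, which is expected to cyclise in benzene between room temperature and 80 °C to the nitro decalin (1S,2R,4aR,8R,8aR)-1-ethenyl-1,2,4a,5-tetramethyl-8-nitro-1,2,3,4,4a,7,8,8a-octahydronaphthalene F3. Radical denitration (Bu3SnH, AIBN, toluene, 110 °C) comes back to the route at 22.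

Step 4. Enantiofacial and chair/boat discrimination may be insufficient for an allyl terminus that carries both a methyl and a silyloxymethyl group, and the Lewis acidic boron reagent may attack the allylic silyl ether. The fallback gives up reagent control for a racemic rearrangement followed by classical resolution. It sets out from 5. LiN(i-Pr)2 and Me3SiCl in THF at −78 °C should give the (E)-O-trimethylsilyl ketene acetal of 5 F4, which rearranges on warming. After hydrolysis the racemic acid is obtained, that is 7 together with its enantiomer (2R,3R)-3-{[(tert-butyldimethylsilyl)oxy]methyl}-2,3-dimethylpent-4-enoic acid F5. Crystallisation with one enantiomer of 1-phenylethylamine, as required to deposit the (2S,3S) acid, is to give the 1-phenylethylammonium salt of 7 F6. Acidification comes back to the route at 7.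

Step 7. The iodide is β-branched and sits next to a quaternary carbon, so substitution may be slow and E2 elimination by the strongly basic dianion may take over. The fallback reverses the polarity of C7 and builds the β-keto ester by carbonyl chemistry. It sets out from 9. Iodine–lithium exchange (t-BuLi, Et2O–pentane, −78 °C) and opening of oxirane should give the alcohol (4R,5S)-5-{[(tert-butyldimethylsilyl)oxy]methyl}-4,5-dimethylhept-6-en-1-ol F7. Dess–Martin oxidation gives the aldehyde (4R,5S)-5-{[(tert-butyldimethylsilyl)oxy]methyl}-4,5-dimethylhept-6-enal F8. Roskamp homologation with methyl 2-diazopropanoate (SnCl2 cat., CH2Cl2) comes back to the route at 12.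

**Further compounds**

F1 | step 16 | (3S,4R,7E)-3-ethenyl-3,4,7,8-tetramethyl-1-nitrodeca-7,9-dien-2-ol (mixture at C2) | C=C[C@@](C(O)C[N+](=O)[O-])(C)[C@H](C)CC/C(C)=C(\C)C=C
F2 | step 16 | (1E,3S,4R,7E)-3-ethenyl-3,4,7,8-tetramethyl-1-nitrodeca-1,7,9-triene | C=C[C@@](/C=C/[N+](=O)[O-])(C)[C@H](C)CC/C(C)=C(\C)C=C
F3 | step 16 | (1S,2R,4aR,8R,8aR)-1-ethenyl-1,2,4a,5-tetramethyl-8-nitro-1,2,3,4,4a,7,8,8a-octahydronaphthalene | C=C[C@@]1(C)[C@H](C)CC[C@@]2(C)C(C)=CC[C@@H]([N+](=O)[O-])[C@H]12
F4 | step 4 | (E)-O-trimethylsilyl ketene acetal of 5 | C/C=C(/O[Si](C)(C)C)OC/C=C(\C)CO[Si](C)(C)C(C)(C)C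
F5 | step 4 | (2R,3R)-3-{[(tert-butyldimethylsilyl)oxy]methyl}-2,3-dimethylpent-4-enoic acid | C=C[C@](CO[Si](C)(C)C(C)(C)C)(C)[C@@H](C)C(=O)O
F6 | step 4 | 1-phenylethylammonium (2S,3S)-3-{[(tert-butyldimethylsilyl)oxy]methyl}-2,3-dimethylpent-4-enoate (cation drawn without its configuration) | C=C[C@@](CO[Si](C)(C)C(C)(C)C)(C)[C@H](C)C(=O)[O-].CC([NH3+])c1ccccc1
F7 | step 7 | (4R,5S)-5-{[(tert-butyldimethylsilyl)oxy]methyl}-4,5-dimethylhept-6-en-1-ol | C=C[C@@](CO[Si](C)(C)C(C)(C)C)(C)[C@H](C)CCCO
F8 | step 7 | (4R,5S)-5-{[(tert-butyldimethylsilyl)oxy]methyl}-4,5-dimethylhept-6-enal | C=C[C@@](CO[Si](C)(C)C(C)(C)C)(C)[C@H](C)CCC=O
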